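The route rests on cutting the C3–C3a bond of the dihydrofuran ring while the O1–C2 aryl ether is already in place. The cut exploits two features. C3 carries the 4-oxygenated phenyl ring and can therefore become a quinone-methide-like cation. C3a, lying between oxygenated C4 and O1-bearing C7a, is the most nucleophilic free carbon of the benzofuran arene. Acid ionisation of a 2-aryloxy-1,2-diarylethanol thus closes the five-membered ring, erases the carbinol centre and sets C3 trans to C2 in one operation. In the precursor the ether carbon is fixed beforehand by a reductive dynamic kinetic resolution, and a bromine marks the future C5, where the chromone is attached later.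

Key step: step 9

Assumption: the sense of selection in step 8 is assigned by analogy with the benzoin case. Only the ether carbon matters, because step 9 destroys the carbinol centre, so the mirror-image catalyst would be used if that carbon came out (S). Racemates are written without stereo marks, except diol 3, which is drawn as one enantiomer.

Step 1
Reactants: 1 resveratrol
Product: 2 (E)-3,4',5-tris(benzyloxy)stilbene
Conditions: BnBr (3.5 equiv), K2CO3, DMF, 60 °C
Reagents that add atoms: benzyl bromide BrCc1ccccc1
Why: Williamson ether synthesis on all three phenols, benzyl being chosen because it keeps the para oxygen a strong donor for the later ionisation, tolerates organolithium and hydride reagents, and leaves at the end under boron trichloride.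

Step 2
Reactants: 2 (E)-3,4',5-tris(benzyloxy)stilbene
Product: 3 rac-threo-1-[4-(benzyloxy)phenyl]-2-[3,5-bis(benzyloxy)phenyl]ethane-1,2-diol
Conditions: K2OsO4·2H2O (2 mol %), NMO (1.5 equiv), THF/t-BuOH/H2O, rt
Reagents that add atoms: N-methylmorpholine N-oxide C[N+]1([O-])CCOCC1; water O
Why: Upjohn syn-dihydroxylation touches only the alkene, whereas a bromohydrin made with an N-bromoimide would risk nuclear bromination of the resorcinol diether ring; the threo relationship created is irrelevant because both centres are flattened or equilibrated later.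

Step 3
Reactants: 3 rac-threo-1-[4-(benzyloxy)phenyl]-2-[3,5-bis(benzyloxy)phenyl]ethane-1,2-diol
Product: 4 rac-1-[4-(benzyloxy)phenyl]-2-[3,5-bis(benzyloxy)phenyl]-2-hydroxyethan-1-one
Conditions: DDQ (1.1 equiv), CH2Cl2, 0 °C to rt
Reagents that add atoms: none
Why: DDQ dehydrogenation of an electron-rich benzylic alcohol by hydride abstraction is feasible only at the carbinol C–H para to a benzyloxy donor (the other carbinol has only meta oxygens), so the carbonyl appears next to the 4-(benzyloxy)phenyl ring, which is also the thermodynamically preferred acyloin isomer.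

Step 4
Reactants: 4 rac-1-[4-(benzyloxy)phenyl]-2-[3,5-bis(benzyloxy)phenyl]-2-hydroxyethan-1-one
Product: 6 rac-2-bromo-1-[4-(benzyloxy)phenyl]-2-[3,5-bis(benzyloxy)phenyl]ethan-1-one, via mesylate 5 (not isolated)
Conditions: Ms2O (1.2 equiv), Et3N, CH2Cl2, −10 °C; then LiBr (5 equiv), THF, rt
Reagents that add atoms: lithium bromide [Li+].[Br-]; methanesulfonic anhydride CS(=O)(=O)OS(C)(=O)=O (mesyl group, in 5 only)
Why: Sulfonylation followed by SN2 displacement with bromide (Finkelstein type) at a carbon activated by carbonyl and aryl groups installs the leaving group without electrophilic bromine, without chloride that would give a mixed halide, and without phosphine that could reduce the product.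

Step 5
Reactants: 7 2,5-dibromohydroquinone
Product: 8 1,4-bis(benzyloxy)-2,5-dibromobenzene
Conditions: BnBr (2.3 equiv), K2CO3, DMF, 60 °C
Reagents that add atoms: benzyl bromide BrCc1ccccc1
Why: Williamson ether synthesis on both phenols of a centrosymmetric substrate, so no selectivity question arises.

Step 6
Reactants: 8 1,4-bis(benzyloxy)-2,5-dibromobenzene
Product: 11 2,5-bis(benzyloxy)-4-bromophenol, via aryllithium 9 (not isolated), via dimethyl boronate 10 (not isolated)
Conditions: n-BuLi (1.0 equiv), THF, −78 °C; B(OMe)3, −78 °C to rt; AcOH, 30% aq H2O2, 0 °C to rt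
Reagents that add atoms: hydrogen peroxide OO; n-butyllithium [Li]CCCC (lithium, in 9 only); trimethyl borate COB(OC)OC (boron group, in 10 only)
Why: Bromine–lithium exchange stops after one bromine with one equivalent of alkyllithium because the two sites are equivalent and a second exchange on an aryllithium is disfavoured, and borate trapping followed by peroxide-induced 1,2-aryl migration (boronate oxidation) turns C–Li into C–OH.

Step 7
Reactants: 6 rac-2-bromo-1-[4-(benzyloxy)phenyl]-2-[3,5-bis(benzyloxy)phenyl]ethan-1-one; 11 2,5-bis(benzyloxy)-4-bromophenol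
Product: 12 rac-2-[2,5-bis(benzyloxy)-4-bromophenoxy]-1-[4-(benzyloxy)phenyl]-2-[3,5-bis(benzyloxy)phenyl]ethan-1-one
Conditions: K2CO3 (1.5 equiv), acetone, 40 °C, N2
Reagents that add atoms: none
Why: Williamson ether synthesis in which the phenoxide displaces the doubly activated secondary bromide by SN2, the ketone having no α′-hydrogen for a Favorskii pathway, and the new centre being formed racemic on purpose because it is equilibrated in the next step.

Step 8
Reactants: 12 rac-2-[2,5-bis(benzyloxy)-4-bromophenoxy]-1-[4-(benzyloxy)phenyl]-2-[3,5-bis(benzyloxy)phenyl]ethan-1-one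
Product: 13 (1R,2R)-2-[2,5-bis(benzyloxy)-4-bromophenoxy]-1-[4-(benzyloxy)phenyl]-2-[3,5-bis(benzyloxy)phenyl]ethan-1-ol
Conditions: RuCl[(S,S)-TsDPEN](p-cymene) (2 mol %), HCO2H/Et3N 5:2, DMF, 40 °C; erythro isomer removed by chromatography and recrystallisation
Reagents that add atoms: none
Why: This is a Noyori–Ikariya asymmetric transfer hydrogenation run as a dynamic kinetic resolution, the type known for benzoins: the proton between carbonyl, aryl and aryloxy groups exchanges fast in the amine-buffered medium, the (S,S)-catalyst sets the carbinol (R) through its usual aryl-ketone face selection and preferentially consumes the (R)-ketone, for which hydride approach is also the Felkin–Anh one anti to the aryloxy group, so the ether carbon is set (R) under catalyst control, and removal of the minor diastereomer discards most of the material with the wrong ether configuration.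

Step 9
Reactants: 13 (1R,2R)-2-[2,5-bis(benzyloxy)-4-bromophenoxy]-1-[4-(benzyloxy)phenyl]-2-[3,5-bis(benzyloxy)phenyl]ethan-1-ol
Product: 15 (2S,3S)-4,7-bis(benzyloxy)-5-bromo-3-[4-(benzyloxy)phenyl]-2-[3,5-bis(benzyloxy)phenyl]-2,3-dihydro-1-benzofuran, via benzylic cation 14 (not isolated)
Conditions: Tf2NH (10 mol %), CH2Cl2/HFIP 9:1, 0.005 M, −40 °C, warmed towards 0 °C only as far as conversion requires; Et3N quench
Reagents that add atoms: none
Why: Protonation and loss of water from the carbinol give cation 14, delocalised onto the para-benzyloxy oxygen like an O-alkylated quinone methide, so the carbinol configuration is erased and any residual carbinol epimer converges on the same intermediate. The free arene carbon ortho to the ether oxygen, activated by that oxygen and by the adjacent benzyloxy group and only slightly deactivated by the meta bromine, attacks the cation and rearomatises, which forms C3–C3a. The closest known reactions are the dehydrative intramolecular Friedel–Crafts cyclisation of 2-aryloxy-1-arylethanols to 3-aryl-2,3-dihydrobenzofurans and the arene trapping of para-quinone-methide-type cations. The dihydrofuran ring closes in a 5-exo-trig mode with respect to the cationic carbon (the π bond consumed points out of the new ring towards the 4-benzyloxyphenyl group), with the arene π bond endocyclic. C3 is set by substrate control from the untouched C2 centre, whose 3,5-bis(benzyloxy)phenyl group blocks one face of the cation in the five-membered transition state, so the two aryl groups end up trans, the arrangement that is also lower in energy, giving (2S,3S) (C2 changes descriptor from R to S only through a priority change). The step needs site selectivity, secured because the other ortho position carries a benzyloxy group and attack by the C2 aryl ring would give a four-membered ring; it also needs closure faster than C2–H loss or a 1,2-hydride shift, favoured by high dilution, a non-nucleophilic counter-ion and low temperature, while C2–O does not ionise because a meta-dioxygenated ring cannot stabilise a cation there.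

Step 10
Reactants: 15 (2S,3S)-4,7-bis(benzyloxy)-5-bromo-3-[4-(benzyloxy)phenyl]-2-[3,5-bis(benzyloxy)phenyl]-2,3-dihydro-1-benzofuran
Product: 17 (2S,3S)-4,7-bis(benzyloxy)-3-[4-(benzyloxy)phenyl]-2-[3,5-bis(benzyloxy)phenyl]-2,3-dihydro-1-benzofuran-5-carboxylic acid, via aryllithium 16 (not isolated)
Conditions: n-BuLi (1.1 equiv), THF, −78 °C, 10 min; dry CO2, −78 °C to 0 °C; 1 M HCl
Reagents that add atoms: carbon dioxide O=C=O; n-butyllithium [Li]CCCC (lithium, in 16 only)
Why: Bromine–lithium exchange at −78 °C is faster than deprotonation at C2–H, C3–H or the benzyl ether methylenes, and immediate carboxylation of the aryllithium supplies the carbon that becomes chromone C2 without touching either stereocentre.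

Step 11
Reactants: 18 2-methylresorcinol
Product: 19 1,3-diisopropoxy-2-methylbenzene
Conditions: 2-bromopropane (3 equiv), K2CO3, DMF, 70 °C
Reagents that add atoms: 2-bromopropane CC(C)Br
Why: Williamson ether synthesis, isopropyl being chosen because it offers no extra arene C–H bonds to the borylation catalyst, withstands alkyllithium and amide bases, and is cleaved by boron trichloride while a methyl ether is not.

Step 12
Reactants: 19 1,3-diisopropoxy-2-methylbenzene
Product: 21 3,5-diisopropoxy-4-methylphenol, via pinacol boronate 20 (not isolated)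
Conditions: [Ir(OMe)(cod)]2 (1.5 mol %), dtbpy (3 mol %), B2pin2 (0.6 equiv), THF, 80 °C; then aq NaOH, 30% H2O2, 0 °C to rt; dil. HCl
Reagents that add atoms: hydrogen peroxide OO; bis(pinacolato)diboron CC1(C)OB(OC1(C)C)B1OC(C)(C)C(C)(C)O1 (boryl group, in 20 only)
Why: Sterically governed iridium-catalysed C–H borylation selects the only C–H of a 1,2,3-trisubstituted benzene that has no ortho substituent, the one para to the methyl group, and boronate oxidation in the same flask delivers the symmetric phenol.

Step 13
Reactants: 21 3,5-diisopropoxy-4-methylphenol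
Product: 22 1,3-diisopropoxy-5-(methoxymethoxy)-2-methylbenzene
Conditions: MOMCl (1.3 equiv), i-Pr2NEt, CH2Cl2, 0 °C to rt
Reagents that add atoms: chloromethyl methyl ether COCCl
Why: O-alkylation to the formaldehyde acetal masks the acidic proton and installs a strong ortho-directing group that mild acid removes without harming isopropyl ethers.

Step 14
Reactants: 22 1,3-diisopropoxy-5-(methoxymethoxy)-2-methylbenzene; 23 methoxyacetyl chloride
Product: 27 1-(6-hydroxy-2,4-diisopropoxy-3-methylphenyl)-2-methoxyethan-1-one, via aryllithium 24 (not isolated), via arylzinc chloride 25 (not isolated), via MOM-protected ketone 26 (not isolated)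
Conditions: n-BuLi (1.1 equiv), THF, 0 °C; ZnCl2 (1.2 equiv), 0 °C to rt; Pd(PPh3)4 (3 mol %), 23 (1.2 equiv), rt; then 3 M HCl in MeOH, 45 °C
Reagents that add atoms: n-butyllithium [Li]CCCC (lithium, in 24 only); zinc chloride Cl[Zn]Cl (zinc and chlorine, in 25 only)
Why: Directed ortho-metalation occurs at one of the two equivalent positions between the acetal and an isopropoxy group, so only the future 6-methyl pattern can arise; Negishi acylation of the arylzinc then gives the ketone without over-addition, which avoids a Lewis-acid Fries shift, in which the methoxyacetyl cation tends to lose carbon monoxide and the ortho isopropyl ether would be cleaved; the acetal next to the new carbonyl then falls off in methanolic acid.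

Step 15
Reactants: 17 (2S,3S)-4,7-bis(benzyloxy)-3-[4-(benzyloxy)phenyl]-2-[3,5-bis(benzyloxy)phenyl]-2,3-dihydro-1-benzofuran-5-carboxylic acid; 27 1-(6-hydroxy-2,4-diisopropoxy-3-methylphenyl)-2-methoxyethan-1-one
Product: 29 3,5-diisopropoxy-2-(methoxyacetyl)-4-methylphenyl ester of acid 17, via acid chloride 28 (not isolated)
Conditions: 1-chloro-N,N,2-trimethylpropenylamine (1.2 equiv), CH2Cl2, 0 °C to rt; then 27, Et3N, DMAP (0.2 equiv), CH2Cl2, 0 °C to rt
Reagents that add atoms: 1-chloro-N,N,2-trimethylpropenylamine CC(C)=C(Cl)N(C)C (chlorine, in 28 only)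
Why: DMAP-catalysed acylation of the hydrogen-bonded phenol by the acid chloride, which is generated under neutral conditions so that neither hydrogen chloride nor a formylating iminium species meets the electron-rich rings.

Step 16
Reactants: 29 3,5-diisopropoxy-2-(methoxyacetyl)-4-methylphenyl ester of acid 17
Product: 30 1-(6-hydroxy-2,4-diisopropoxy-3-methylphenyl)-2-methoxy-3-[(2S,3S)-dihydrobenzofuran-5-yl]propane-1,3-dione (aryl group as in 17; the central carbon is labile)
Conditions: LiHMDS (3 equiv), THF, −78 °C to −10 °C; AcOH quench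
Reagents that add atoms: none
Why: In this Baker–Venkataraman rearrangement the lithium enolate of the α-methoxy ketone attacks the neighbouring aryl ester through a six-membered transition state and releases the phenoxide, while a cold amide base leaves C3–H alone, whose removal would open the dihydrofuran ring, and the new central carbon disappears as a stereocentre in the next step.

Step 17
Reactants: 30 1-(6-hydroxy-2,4-diisopropoxy-3-methylphenyl)-2-methoxy-3-[(2S,3S)-dihydrobenzofuran-5-yl]propane-1,3-dione
Product: 31 2-{(2S,3S)-4,7-bis(benzyloxy)-3-[4-(benzyloxy)phenyl]-2-[3,5-bis(benzyloxy)phenyl]-2,3-dihydro-1-benzofuran-5-yl}-5,7-diisopropoxy-3-methoxy-6-methyl-4H-chromen-4-one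
Conditions: p-TsOH·H2O (0.2 equiv), toluene, 80 °C
Reagents that add atoms: none
Why: Acid-catalysed cyclodehydration, in which the phenol adds to the aroyl carbonyl and the hemiketal loses water to give the conjugated pyranone, runs under catalytic sulfonic acid that leaves benzyl and isopropyl aryl ethers and the now acyl-deactivated dihydrobenzofuran intact.

Step 18
Reactants: 31 protected 3-methoxyflavone
Product: 32 2-[(2S,3S)-2-(3,5-dihydroxyphenyl)-4,7-dihydroxy-3-(4-hydroxyphenyl)-2,3-dihydro-1-benzofuran-5-yl]-5,7-dihydroxy-3-methoxy-6-methyl-4H-chromen-4-one (CNP0218412.2)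
Conditions: BCl3 (1 M in CH2Cl2, 20 equiv), pentamethylbenzene (15 equiv), CH2Cl2, −78 °C, then 0 °C; MeOH/H2O quench
Reagents that add atoms: none
Why: Boron trichloride cleaves ethers whose alkyl group leaves as a stabilised cation (benzyl at −78 °C, isopropyl on warming), pentamethylbenzene intercepts the benzyl cations before they alkylate the freed resorcinol rings, and the 3-methyl ether persists because methyl cannot ionise and the C4 carbonyl is tied up in a six-membered boron chelate with the 5-oxygen.

Compound list
1 | resveratrol | Oc1ccc(/C=C/c2cc(O)cc(O)c2)cc1 | starting material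
2 | (E)-3,4',5-tris(benzyloxy)stilbene | C(Oc1ccc(/C=C/c2cc(OCc3ccccc3)cc(OCc3ccccc3)c2)cc1)c1ccccc1 | intermediate
3 | rac-threo-1-[4-(benzyloxy)phenyl]-2-[3,5-bis(benzyloxy)phenyl]ethane-1,2-diol (racemate, (1R,2R) form drawn) | O[C@H](c1ccc(OCc2ccccc2)cc1)[C@H](O)c1cc(OCc2ccccc2)cc(OCc2ccccc2)c1 | intermediate
4 | rac-1-[4-(benzyloxy)phenyl]-2-[3,5-bis(benzyloxy)phenyl]-2-hydroxyethan-1-one | O=C(c1ccc(OCc2ccccc2)cc1)C(O)c1cc(OCc2ccccc2)cc(OCc2ccccc2)c1 | intermediate
5 | methanesulfonate of 4 (racemic) | O=C(c1ccc(OCc2ccccc2)cc1)C(OS(C)(=O)=O)c1cc(OCc2ccccc2)cc(OCc2ccccc2)c1 | intermediate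
6 | rac-2-bromo-1-[4-(benzyloxy)phenyl]-2-[3,5-bis(benzyloxy)phenyl]ethan-1-one | O=C(c1ccc(OCc2ccccc2)cc1)C(Br)c1cc(OCc2ccccc2)cc(OCc2ccccc2)c1 | intermediate
7 | 2,5-dibromohydroquinone | Oc1cc(Br)c(O)cc1Br | starting material
8 | 1,4-bis(benzyloxy)-2,5-dibromobenzene | Brc1cc(OCc2ccccc2)c(Br)cc1OCc1ccccc1 | intermediate
9 | 2,5-bis(benzyloxy)-4-bromophenyllithium | [Li]c1cc(OCc2ccccc2)c(Br)cc1OCc1ccccc1 | intermediate
10 | dimethyl [2,5-bis(benzyloxy)-4-bromophenyl]boronate | COB(OC)c1cc(OCc2ccccc2)c(Br)cc1OCc1ccccc1 | intermediate
11 | 2,5-bis(benzyloxy)-4-bromophenol | Oc1cc(OCc2ccccc2)c(Br)cc1OCc1ccccc1 | intermediate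
12 | rac-2-[2,5-bis(benzyloxy)-4-bromophenoxy]-1-[4-(benzyloxy)phenyl]-2-[3,5-bis(benzyloxy)phenyl]ethan-1-one | O=C(c1ccc(OCc2ccccc2)cc1)C(Oc1cc(OCc2ccccc2)c(Br)cc1OCc1ccccc1)c1cc(OCc2ccccc2)cc(OCc2ccccc2)c1 | intermediate
13 | (1R,2R)-2-[2,5-bis(benzyloxy)-4-bromophenoxy]-1-[4-(benzyloxy)phenyl]-2-[3,5-bis(benzyloxy)phenyl]ethan-1-ol | O[C@H](c1ccc(OCc2ccccc2)cc1)[C@@H](c1cc(OCc2ccccc2)cc(OCc2ccccc2)c1)Oc1cc(OCc2ccccc2)c(Br)cc1OCc1ccccc1 | intermediate
14 | 4-(benzyloxy)benzylic cation derived from 13, ether carbon unchanged | [CH+](c1ccc(OCc2ccccc2)cc1)[C@@H](c1cc(OCc2ccccc2)cc(OCc2ccccc2)c1)Oc1cc(OCc2ccccc2)c(Br)cc1OCc1ccccc1 | intermediate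
15 | (2S,3S)-4,7-bis(benzyloxy)-5-bromo-3-[4-(benzyloxy)phenyl]-2-[3,5-bis(benzyloxy)phenyl]-2,3-dihydro-1-benzofuran | Brc1cc(OCc2ccccc2)c2c(c1OCc1ccccc1)[C@H](c1ccc(OCc3ccccc3)cc1)[C@@H](c1cc(OCc3ccccc3)cc(OCc3ccccc3)c1)O2 | intermediate
16 | 5-lithio derivative of 15 | [Li]c1cc(OCc2ccccc2)c2c(c1OCc1ccccc1)[C@H](c1ccc(OCc3ccccc3)cc1)[C@@H](c1cc(OCc3ccccc3)cc(OCc3ccccc3)c1)O2 | intermediate
17 | (2S,3S)-4,7-bis(benzyloxy)-3-[4-(benzyloxy)phenyl]-2-[3,5-bis(benzyloxy)phenyl]-2,3-dihydro-1-benzofuran-5-carboxylic acid | O=C(O)c1cc(OCc2ccccc2)c2c(c1OCc1ccccc1)[C@H](c1ccc(OCc3ccccc3)cc1)[C@@H](c1cc(OCc3ccccc3)cc(OCc3ccccc3)c1)O2 | intermediate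
18 | 2-methylresorcinol | Cc1c(O)cccc1O | starting material
19 | 1,3-diisopropoxy-2-methylbenzene | Cc1c(OC(C)C)cccc1OC(C)C | intermediate
20 | 2-(3,5-diisopropoxy-4-methylphenyl)-4,4,5,5-tetramethyl-1,3,2-dioxaborolane | Cc1c(OC(C)C)cc(B2OC(C)(C)C(C)(C)O2)cc1OC(C)C | intermediate
21 | 3,5-diisopropoxy-4-methylphenol | Cc1c(OC(C)C)cc(O)cc1OC(C)C | intermediate
22 | 1,3-diisopropoxy-5-(methoxymethoxy)-2-methylbenzene | COCOc1cc(OC(C)C)c(C)c(OC(C)C)c1 | intermediate
23 | methoxyacetyl chloride | COCC(=O)Cl | starting material
24 | 2,4-diisopropoxy-6-(methoxymethoxy)-3-methylphenyllithium | [Li]c1c(OCOC)cc(OC(C)C)c(C)c1OC(C)C | intermediate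
25 | [2,4-diisopropoxy-6-(methoxymethoxy)-3-methylphenyl]zinc chloride | Cl[Zn]c1c(OCOC)cc(OC(C)C)c(C)c1OC(C)C | intermediate
26 | 1-[2,4-diisopropoxy-6-(methoxymethoxy)-3-methylphenyl]-2-methoxyethan-1-one | COCC(=O)c1c(OCOC)cc(OC(C)C)c(C)c1OC(C)C | intermediate
27 | 1-(6-hydroxy-2,4-diisopropoxy-3-methylphenyl)-2-methoxyethan-1-one | COCC(=O)c1c(O)cc(OC(C)C)c(C)c1OC(C)C | intermediate
28 | acid chloride of 17 | O=C(Cl)c1cc(OCc2ccccc2)c2c(c1OCc1ccccc1)[C@H](c1ccc(OCc3ccccc3)cc1)[C@@H](c1cc(OCc3ccccc3)cc(OCc3ccccc3)c1)O2 | intermediate
29 | 3,5-diisopropoxy-2-(methoxyacetyl)-4-methylphenyl ester of 17 | COCC(=O)c1c(OC(=O)c2cc(OCc3ccccc3)c3c(c2OCc2ccccc2)[C@H](c2ccc(OCc4ccccc4)cc2)[C@@H](c2cc(OCc4ccccc4)cc(OCc4ccccc4)c2)O3)cc(OC(C)C)c(C)c1OC(C)C | intermediate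
30 | α-methoxy 1,3-diketone (central carbon labile, ring centres 2S,3S) | COC(C(=O)c1c(O)cc(OC(C)C)c(C)c1OC(C)C)C(=O)c1cc(OCc2ccccc2)c2c(c1OCc1ccccc1)[C@H](c1ccc(OCc3ccccc3)cc1)[C@@H](c1cc(OCc3ccccc3)cc(OCc3ccccc3)c1)O2 | intermediate
31 | fully protected 3-methoxyflavone (five benzyl, two isopropyl ethers; 2S,3S) | COc1c(-c2cc(OCc4ccccc4)c3c(c2OCc2ccccc2)[C@H](c2ccc(OCc4ccccc4)cc2)[C@@H](c2cc(OCc4ccccc4)cc(OCc4ccccc4)c2)O3)oc2cc(OC(C)C)c(C)c(OC(C)C)c2c1=O | intermediate
32 | CNP0218412.2, 2-[(2S,3S)-2-(3,5-dihydroxyphenyl)-4,7-dihydroxy-3-(4-hydroxyphenyl)-2,3-dihydro-1-benzofuran-5-yl]-5,7-dihydroxy-3-methoxy-6-methyl-4H-chromen-4-one | COc1c(-c2cc(O)c3c(c2O)[C@H](c2ccc(O)cc2)[C@@H](c2cc(O)cc(O)c2)O3)oc2cc(O)c(C)c(O)c2c1=O | target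

Total step count: 18.
Longest linear sequence: 12 steps (1, 2, 3, 4, 7, 8, 9, 10, 15, 16, 17, 18).

Steps most likely to fail

Step 8. Hydride transfer to a hindered, electron-rich ketone may be sluggish. The catalyst may also discriminate too weakly between the two interconverting ketone enantiomers, which would erode configurational purity at the ether carbon and hence the enantiomeric purity of everything downstream. The fallback replaces asymmetric catalysis by a racemic series with a resolution. Setting out from 12, sodium borohydride in THF/MeOH at 0 °C would give the racemic alcohol as a mixture of carbinol epimers F1. Both epimers would converge under the conditions of step 9 on the racemic trans bromide F2. Preparative chromatography on a polysaccharide chiral stationary phase would then separate the enantiomers. The (2S,3S) enantiomer is 15, where the route is rejoined.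

Step 9. Loss of the C2 proton or a 1,2-hydride shift in the cation may run ahead of ring closure, and both end in cleavage of the aryl ether. The resorcinol diether ring of a second molecule may intercept the cation, or the facial bias at C3 may be weak. All of these become more likely if ionisation only starts at temperatures where the side pathways are fast. The fallback replaces direct dehydration by a pre-activated leaving group. Setting out from 13, trichloroacetonitrile and catalytic DBU in CH2Cl2 at 0 °C would give the benzylic trichloroacetimidate F3. This should ionise with catalytic TMSOTf in dilute CH2Cl2 at −78 °C, with neither water nor a strong protic acid in the flask. The same Friedel–Crafts closure can then occur at the lowest possible temperature and lead back to 15.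

Step 18. Forcing the slow 7-O-isopropyl ether may cause chelation-assisted loss of the 3-methyl ether. C-benzylation of the freed phenol rings may occur if scavenging lags, and the dihydrofuran ring may open under the large excess of Lewis acid. The fallback splits the deprotection into two orthogonal stages. Setting out from 31, hydrogenolysis (H2 at 1 atm, Pd/C, THF/MeOH, rt, stopped once the benzyl ethers are consumed) would give the 5,7-di-O-isopropyl pentaphenol F4; 2-aryl-2,3-dihydrobenzofurans normally survive such conditions. The two remaining ethers would then be cleaved with a small excess of BCl3 in CH2Cl2 (−78 °C to 0 °C), with no benzyl cations present, to reach 32.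

Further compounds
F1 | step 8 | racemic 2-[2,5-bis(benzyloxy)-4-bromophenoxy]-1-[4-(benzyloxy)phenyl]-2-[3,5-bis(benzyloxy)phenyl]ethan-1-ol, mixture of carbinol epimers | OC(c1ccc(OCc2ccccc2)cc1)C(c1cc(OCc2ccccc2)cc(OCc2ccccc2)c1)Oc1cc(OCc2ccccc2)c(Br)cc1OCc1ccccc1
F2 | step 8 | racemic trans bromide, 15 together with its (2R,3R) mirror image (the mirror image is drawn) | Brc1cc(OCc2ccccc2)c2c(c1OCc1ccccc1)[C@@H](c1ccc(OCc3ccccc3)cc1)[C@H](c1cc(OCc3ccccc3)cc(OCc3ccccc3)c1)O2
F3 | step 9 | (1R,2R) benzylic trichloroacetimidate of 13 | ClC(Cl)(Cl)C(=N)O[C@H](c1ccc(OCc2ccccc2)cc1)[C@@H](c1cc(OCc2ccccc2)cc(OCc2ccccc2)c1)Oc1cc(OCc2ccccc2)c(Br)cc1OCc1ccccc1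
F4 | step 18 | 5,7-di-O-isopropyl ether of the target (five phenols free; 2S,3S) | COc1c(-c2cc(O)c3c(c2O)[C@H](c2ccc(O)cc2)[C@@H](c2cc(O)cc(O)c2)O3)oc2cc(OC(C)C)c(C)c(OC(C)C)c2c1=O
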